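The route rests on reading the target as benzoic acid added in SN2′ fashion across an oxygen bridge. The free hydroxyl on C2, the trans benzoate on C3 and the C4=C5 alkene of the cyclohexene ring, with the C1–C6 oxirane cis to O2, are exactly what a rhodium-catalysed opening of a C2–O–C5 bridged 7-oxanorbornene by benzoate would leave. That one operation installs the secondary benzoate, frees O2 already differentiated from the other oxygens, and unveils the vinyl epoxide. Its precursor is an enantiopure 7-oxanorbornene bearing an exo epoxide and an endo CH2OBz group, assembled from furan and methyl propiolate by Diels–Alder reaction, nucleophilic epoxidation, reduction and lipase resolution.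

Key step: step 5

Remark on numbering: ring atoms carry the target's numbers throughout (C1 = oxirane carbon bearing CH2OBz, C2 = carbinol carbon, C3 = benzoate carbon, C4=C5 alkene, C6 = oxirane CH); in the bicyclic precursors the oxygen bridge joins C2 and C5, and racemates are written with the SMILES of the enantiomer carried on.

Assumption: the lipase is taken to benzoylate the drawn enantiomer of the racemic epoxy alcohol; should it prefer the mirror image, the alcohol left over is the drawn one and BzCl/pyridine converts it into the same primary benzoate.

Step 1
Reactants: 1 furan; 2 methyl propiolate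
Product: 3 methyl 7-oxabicyclo[2.2.1]hepta-2,5-diene-2-carboxylate (racemic; bridgehead hydrogens necessarily cis)
Conditions: AlCl3 (1 equiv), furan (5 equiv), CH2Cl2, −20 to 0 °C; cold aq. NaHCO3 quench; crude product used the same day
Reagents that add atoms: none
Why: Lewis-acid-promoted Diels–Alder reaction in which AlCl3 bound to the ester lowers the alkyne LUMO so that furan adds below 0 °C, where the acid-labile adduct (prone to isomerise to a hydroxybenzoate) survives; the two bridgehead centres form together by suprafacial addition, as a racemate.

Step 2
Reactants: 3 methyl 7-oxabicyclo[2.2.1]hepta-2,5-diene-2-carboxylate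
Product: 4 methyl 3,8-dioxatricyclo[3.2.1.0(2,4)]oct-6-ene-2-carboxylate (racemic; epoxide exo, on the face of the bridging oxygen; ester endo)
Conditions: t-BuOOH (1.5 equiv, anhydrous), DBU (0.3 equiv), CH2Cl2, 0 °C
Reagents that add atoms: tert-butyl hydroperoxide, CC(C)(C)OO
Why: Weitz–Scheffer nucleophilic epoxidation, in which the peroxide anion adds in conjugate fashion only to the strained acrylate C=C (the unactivated alkene is inert to a nucleophilic oxidant) from the convex exo face and the ester enolate then closes on the O–O bond, setting C1 and C6 together with the oxirane oxygen syn to the bridge.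

Step 3
Reactants: 4 methyl 3,8-dioxatricyclo[3.2.1.0(2,4)]oct-6-ene-2-carboxylate
Product: 5 [3,8-dioxatricyclo[3.2.1.0(2,4)]oct-6-en-2-yl]methanol (racemic; exo epoxide, endo CH2OH on the oxirane carbon next to a bridgehead)
Conditions: NaBH4 (2 equiv), MeOH, 0 °C to rt
Reagents that add atoms: none
Why: Borohydride reduction of an ester, feasible here because the α-oxygen of a glycidic ester makes the carbonyl electrophilic enough for NaBH4 in methanol, conditions that leave the epoxide, the ether bridge and the alkene alone and touch no stereocentre.

Step 4
Reactants: 5 racemic epoxy alcohol; 6 vinyl benzoate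
Product: 7 [(1S,2S,4R,5R)-3,8-dioxatricyclo[3.2.1.0(2,4)]oct-6-en-2-yl]methyl benzoate (single enantiomer; exo epoxide, endo CH2OBz)
Conditions: Novozym 435 (immobilised Candida antarctica lipase B; Burkholderia cepacia lipase as second choice), vinyl benzoate (3 equiv), MTBE, 40 °C, stopped near half conversion; chromatography; ee by chiral HPLC and absolute configuration checked before use
Reagents that add atoms: none
Why: Lipase-catalysed kinetic resolution by irreversible transesterification from an enol ester (the vinyl alcohol released tautomerises to acetaldehyde), in which the enzyme should tell apart the two hands of the quaternary centre next to the CH2OH group so that one enantiomer is benzoylated and separated from the other; no stereocentre is formed and the neutral medium spares epoxide and bridge.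

Step 5
Reactants: 7 enantiopure epoxy-7-oxanorbornene benzoate; 8 benzoic acid
Product: 9 [(1S,2S,3R,6R)-3-(benzoyloxy)-2-hydroxy-7-oxabicyclo[4.1.0]hept-4-en-1-yl]methyl benzoate (oxirane oxygen and C2 hydroxyl on one face, C3 benzoate and CH2OBz on the other)
Conditions: [Rh(cod)Cl]2 (2.5 mol %), (R)-1-[(S)-2-(diphenylphosphino)ferrocenyl]ethyldi-tert-butylphosphine or its mirror image (6 mol %, hand fixed by a two-run screen), AgOTf (6 mol %) then Bu4NI (12 mol %), BzOH (1.1 equiv), Et3N (0.5 equiv), THF, 50 °C; neutral work-up, no base
Reagents that add atoms: none
Why: Proposed new method: monovalent rhodium held on the exo face by the C3=C4 alkene and the bridging oxygen should insert into the C5–O bond with retention, irreversibly because the bicyclic strain is released, to give a trivalent rhodium C3–C4–C5 allyl carrying the C2 alkoxide, which benzoic acid protonates, and benzoate then attacks C3 on the face opposite the metal (overall SN2′) and returns the catalyst. The closest known reaction type is the rhodium/ferrocenyl-diphosphine asymmetric ring opening of oxabenzonorbornadienes and simple 7-oxanorbornenes by carboxylates, phenols and amines to trans-1,2 products; an epoxide-fused, merely pseudo-symmetric 7-oxanorbornene has not been put through it. No ring is closed: the oxygen bridge is opened, and the cyclohexene and oxirane rings are carried over unchanged. The only new stereocentre, C3, is fixed by the anti relationship between nucleophile and rhodium, which puts the benzoate on the former endo face, trans to the C2 hydroxyl, while C1, C2 and C6 are untouched. The step needs ionisation of the C5–O and not the C2–O bridgehead bond, which the matched hand of the ligand acting on the resolved substrate should secure (the mismatched pairing, and any residual antipode, should end as a separable regioisomer), and it must spare the vinyl epoxide of the product, which the much greater reactivity of the strained bridge together with a near-stoichiometric charge of benzoate should secure. The substrate's own C1–C6 epoxide is not allylic and gives the metal no handle, and the base-free work-up guards against O3-to-O2 benzoyl shift and Payne rearrangement.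

Compound list
1 | furan | c1ccoc1 | starting material
2 | methyl propiolate | C#CC(=O)OC | starting material
3 | methyl 7-oxabicyclo[2.2.1]hepta-2,5-diene-2-carboxylate (racemic) | COC(=O)C1=C[C@H]2C=C[C@@H]1O2 | intermediate
4 | methyl 3,8-dioxatricyclo[3.2.1.0(2,4)]oct-6-ene-2-carboxylate (racemic, exo epoxide) | COC(=O)[C@@]12O[C@@H]1[C@@H]3O[C@H]2C=C3 | intermediate
5 | [3,8-dioxatricyclo[3.2.1.0(2,4)]oct-6-en-2-yl]methanol (racemic, exo epoxide) | OC[C@@]12O[C@@H]1[C@@H]3O[C@H]2C=C3 | intermediate
6 | vinyl benzoate | C=COC(=O)c1ccccc1 | starting material
7 | [(1S,2S,4R,5R)-3,8-dioxatricyclo[3.2.1.0(2,4)]oct-6-en-2-yl]methyl benzoate | O=C(c1ccccc1)OC[C@@]12O[C@@H]1[C@@H]3O[C@H]2C=C3 | intermediate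
8 | benzoic acid | OC(=O)c1ccccc1 | starting material
9 | [(1S,2S,3R,6R)-3-(benzoyloxy)-2-hydroxy-7-oxabicyclo[4.1.0]hept-4-en-1-yl]methyl benzoate | O=C(OC[C@@]12O[C@@H]1C=C[C@@H](OC(=O)c1ccccc1)[C@@H]2O)c1ccccc1 | target

Total step count: 5. Longest linear sequence: 5 steps (1 and 2 to 9).

Steps most likely to fail

Step 5 (the proposed new method). The metal may insert into the C2–O instead of the C5–O bridgehead bond and so deliver the regioisomeric hydroxy benzoate. It may also insert only sluggishly into this non-benzo bicycle, or go on to ionise the vinyl epoxide of the product. The fallback uses known reactions only and replaces the metal-catalysed opening by an ester-directed one; it sets out from racemic 4 and comes back to the route at 9.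
- SmI2 (THF/MeOH, −78 °C) should cleave the α C–O bond of the glycidic ester to give methyl 3-exo-hydroxy-7-oxabicyclo[2.2.1]hept-5-ene-2-carboxylate F1.
- LiHMDS (2.2 equiv, THF, −78 to 0 °C) should then open the oxygen bridge by E1cB elimination from the ester enolate (the β-alkoxide cannot leave, the strained bridge can) to give methyl cis-5,6-dihydroxycyclohexa-1,3-diene-1-carboxylate F2.
- DIBAL (CH2Cl2, −78 °C) should reduce the ester to 3-(hydroxymethyl)cyclohexa-3,5-diene-cis-1,2-diol F3.
- VO(acac)2/t-BuOOH should epoxidise the trisubstituted alkene, which is allylic to two hydroxyls, cis to the ring hydroxyl and give the all-cis 1-(hydroxymethyl)-7-oxabicyclo[4.1.0]hept-4-ene-2,3-diol F4.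
- The lipase with vinyl benzoate 6 should benzoylate the primary hydroxyl with kinetic resolution to give the all-cis epoxy diol primary benzoate F5.
- A Mitsunobu reaction (PPh3, DIAD, benzoic acid 8) at the more reactive allylic C3 hydroxyl, rather than the hindered C2 hydroxyl beside the quaternary oxirane carbon, should install the second benzoate with inversion and give 9.

In this sequence O2 stems from the epoxide oxygen of 4, O3 from the bridge, and the oxirane is introduced anew.

Step 4. The lipase may discriminate poorly at a quaternary centre, or benzoyl transfer from the enol ester may be too slow, so that neither fraction reaches useful enantiomeric purity. The fallback is a covalent diastereomer resolution; it sets out from racemic 5 and comes back at 7.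
- Acylation with (1S,4R)-camphanoyl chloride (Et3N, DMAP, CH2Cl2) should give two diastereomers, the camphanate of the wanted alcohol F6 and the camphanate of its antipode F7.
- These are separated by crystallisation or chromatography; a crystal structure of either also fixes the absolute configuration against the known camphanoyl unit.
- K2CO3 in methanol should release from F6 the single-enantiomer epoxy alcohol F8, and BzCl/pyridine should convert it into 7.

Step 2. The hydroperoxide anion may add without closing the ring or attack the ester, or the base may trigger opening and aromatisation of the strained diene ester. The fallback reduces first and then epoxidises electrophilically under hydroxyl direction; it sets out from 3 and comes back at 5, bypassing 4.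
- DIBAL (CH2Cl2, −78 °C) should reduce the ester to (7-oxabicyclo[2.2.1]hepta-2,5-dien-2-yl)methanol F9.
- Its allylic hydroxyl should then direct VO(acac)2/t-BuOOH to its own trisubstituted alkene on the open exo face, giving 5.

Further compounds
F1 | step 5 | methyl 3-exo-hydroxy-7-oxabicyclo[2.2.1]hept-5-ene-2-carboxylate (racemic, epimers at the ester carbon) | COC(=O)C1[C@@H](O)[C@@H]2C=C[C@H]1O2
F2 | step 5 | methyl cis-5,6-dihydroxycyclohexa-1,3-diene-1-carboxylate (racemic) | COC(=O)C1=CC=C[C@H](O)[C@@H]1O
F3 | step 5 | 3-(hydroxymethyl)cyclohexa-3,5-diene-cis-1,2-diol (racemic) | OCC1=CC=C[C@H](O)[C@@H]1O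
F4 | step 5 | all-cis 1-(hydroxymethyl)-7-oxabicyclo[4.1.0]hept-4-ene-2,3-diol (racemic) | OC[C@@]12O[C@@H]1C=C[C@H](O)[C@@H]2O
F5 | step 5 | all-cis (2,3-dihydroxy-7-oxabicyclo[4.1.0]hept-4-en-1-yl)methyl benzoate (single enantiomer) | O=C(OC[C@@]12O[C@@H]1C=C[C@H](O)[C@@H]2O)c1ccccc1
F6 | step 4 | (1S,4R)-camphanate of the wanted enantiomer of 5 | O=C(OC[C@@]12O[C@@H]1[C@@H]3O[C@H]2C=C3)[C@]45OC(=O)[C@](C)(CC4)C5(C)C
F7 | step 4 | (1S,4R)-camphanate of the antipode of 5 | O=C(OC[C@]12O[C@H]1[C@H]3O[C@@H]2C=C3)[C@]45OC(=O)[C@](C)(CC4)C5(C)C
F8 | step 4 | single-enantiomer epoxy alcohol (the drawn hand of 5) | OC[C@@]12O[C@@H]1[C@@H]3O[C@H]2C=C3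
F9 | step 2 | (7-oxabicyclo[2.2.1]hepta-2,5-dien-2-yl)methanol (racemic) | OCC1=C[C@H]2C=C[C@@H]1O2
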